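1. Rings: A = methylcyclopentane carrying the trisubstituted alkene carbon, B = cyclohexene, C = 1,3-dimethylcyclopentane with the side chain, D = methylcyclopentane fused to B. The epoxy diol chain is cut back (epoxide from a diol monosulfonate, diol by OsO4 on an E-allylic alcohol, C–C bond by Ni/Cr alkenylation) to a tetracyclic CH2CHO core.
2. The two secondary methyl centres (rings A and D) come from two exocyclic methylenes reduced together by diimide; the ring A methylene comes from a ketone by Wittig reaction.
3. Key disconnection of that tetracyclic dienone: ring B at its C=C and ring D at the bond between the B/D fusion CH and the quaternary carbon shared by A, B and D. The precursor is a ring C aldehyde–acid carrying a 3-(alk-1-en-2-yl)cyclopent-2-enone (ring A); forward, a decarboxylative radical 5-exo closure of ring D is followed by aldol condensation closing ring B.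
4. Enabling feature: the quaternary carbon shared by A, B and D is β to the methyl-bearing ring A carbon. With that carbon as C=O, the shared carbon is an enone β-carbon (radical acceptor) and the ring A alkene carbon is the enone α-carbon (enolate), which condenses with the ring B alkene CH held as an aldehyde. This CH and the B/D fusion CH are cis-1,2 on ring C, so both are released from one cis-fused δ-lactone.
5. Ring order: ring C from 2,5-dimethylcyclopentanone (quaternary centres by Pd-allylation and hydroxymethylation) → temporary lactone ring → ring A attached by Suzuki coupling → ring D, then ring B (key step) → side chain.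

Key step: step 14

Remark: 3-bromobut-3-en-1-ol, 3-bromocyclopent-2-en-1-one and (E)-3-iodo-2-methylprop-2-en-1-ol are taken as catalogue chemicals.

Step 1
Reactants: 1 2,5-dimethylcyclopentan-1-one (commercial cis/trans mixture)
Product: 2 [(2,5-dimethylcyclopent-1-en-1-yl)oxy]trimethylsilane (racemic)
Conditions: TMSOTf, Et3N, CH2Cl2, 0 °C
Reagents that add atoms: trimethylsilyl trifluoromethanesulfonate, C[Si](C)(C)OS(=O)(=O)C(F)(F)F
Why: Soft enolization and O-silylation; both α-carbons are equivalent, so a single tetrasubstituted silyl enol ether should form and no stereocentre is fixed yet.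

Step 2
Reactants: 2 [(2,5-dimethylcyclopent-1-en-1-yl)oxy]trimethylsilane
Product: 3 (2R)-2,5-dimethyl-2-(prop-2-en-1-yl)cyclopentan-1-one (both epimers at the methine carbon)
Conditions: Pd2(dba)3 (2.5 mol %), (R)-t-Bu-PHOX (6 mol %), diallyl carbonate, Bu4N[Ph3SiF2] (35 mol %), THF, 25 °C
Reagents that add atoms: diallyl carbonate, C=CCOC(=O)OCC=C
Why: Enantioselective Tsuji-type allylic alkylation in which fluoride frees the enolate, zerovalent palladium with the PHOX ligand ionizes diallyl carbonate, and C–C bond formation in the chiral π-allyl complex should set the allyl-bearing quaternary centre as R (ligand control), while the other α-centre stays epimeric and is planarized in step 3.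

Step 3
Reactants: 3 (2R)-2,5-dimethyl-2-(prop-2-en-1-yl)cyclopentan-1-one
Product: 4 {[(5R)-2,5-dimethyl-5-(prop-2-en-1-yl)cyclopent-1-en-1-yl]oxy}trimethylsilane
Conditions: LiN(i-Pr)2, THF, −78 → 0 °C; TMSCl
Reagents that add atoms: chlorotrimethylsilane, C[Si](C)(C)Cl
Why: Deprotonation of the only remaining α-hydrogen and O-silylation (enolate trapping) should give one regiodefined tetrasubstituted silyl enol ether with the quaternary centre untouched.

Step 4
Reactants: 4 {[(5R)-2,5-dimethyl-5-(prop-2-en-1-yl)cyclopent-1-en-1-yl]oxy}trimethylsilane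
Product: 5 (2R,5R)-5-(hydroxymethyl)-2,5-dimethyl-2-(prop-2-en-1-yl)cyclopentan-1-one
Conditions: 35% aq. HCHO, Sc(OTf)3 (10 mol %), chiral 6,6'-bis(1-hydroxy-2,2-dimethylpropyl)-2,2'-bipyridine (12 mol %, matched enantiomer), DME/H2O, −20 °C
Reagents that add atoms: formaldehyde, C=O
Why: Lewis-acid-catalysed aqueous Mukaiyama aldol reaction (hydroxymethylation) in which formaldehyde should add to the enol ether face anti to the allyl group on the neighbouring quaternary carbon, a bias reinforced by the matched chiral Sc complex, giving the second quaternary centre with the two methyls trans.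

Step 5
Reactants: 5 (2R,5R)-5-(hydroxymethyl)-2,5-dimethyl-2-(prop-2-en-1-yl)cyclopentan-1-one
Product: 6 [(1R,3R)-1,3-dimethyl-2-oxo-3-(prop-2-en-1-yl)cyclopentyl]methyl 2-(diethoxyphosphoryl)acetate
Conditions: (EtO)2P(O)CH2CO2H, DCC, DMAP (cat.), CH2Cl2, 0 °C → rt
Reagents that add atoms: 2-(diethoxyphosphoryl)acetic acid, CCOP(=O)(CC(=O)O)OCC
Why: Steglich esterification of the neopentyl primary alcohol, which affects no stereocentre.

Step 6
Reactants: 6 [(1R,3R)-1,3-dimethyl-2-oxo-3-(prop-2-en-1-yl)cyclopentyl]methyl 2-(diethoxyphosphoryl)acetate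
Product: 7 (5R,7aS)-5,7a-dimethyl-5-(prop-2-en-1-yl)-5,6,7,7a-tetrahydrocyclopenta[c]pyran-3(1H)-one
Conditions: NaH, THF, 0 → 50 °C
Reagents that add atoms: none
Why: Intramolecular Horner–Wadsworth–Emmons olefination in which the tether delivers the phosphonate carbanion to the doubly α-quaternary ketone through a six-membered ring, and the alkene can only form toward the lactone α-carbon.

Step 7
Reactants: 7 (5R,7aS)-5,7a-dimethyl-5-(prop-2-en-1-yl)-5,6,7,7a-tetrahydrocyclopenta[c]pyran-3(1H)-one
Product: 9 (5R,7aS)-5-(1,3-dioxolan-2-ylmethyl)-5,7a-dimethyl-5,6,7,7a-tetrahydrocyclopenta[c]pyran-3(1H)-one, via aldehyde 8 (not isolated)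
Conditions: OsO4 (2 mol %), NaIO4, 2,6-lutidine, dioxane/H2O, rt; then HOCH2CH2OH, p-TsOH (cat.), benzene, reflux (−H2O)
Reagents that add atoms: ethane-1,2-diol, OCCO
Why: Lemieux–Johnson cleavage should select the terminal alkene over the hindered electron-poor conjugated one, and acid-catalysed acetalization then masks the aldehyde as a base-stable dioxolane.

Step 8
Reactants: 9 (5R,7aS)-5-(1,3-dioxolan-2-ylmethyl)-5,7a-dimethyl-5,6,7,7a-tetrahydrocyclopenta[c]pyran-3(1H)-one
Product: 10 (4aR,5R,7aS)-5-(1,3-dioxolan-2-ylmethyl)-5,7a-dimethylhexahydrocyclopenta[c]pyran-3(1H)-one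
Conditions: H2 (4 atm), Pd/C, EtOAc, rt
Reagents that add atoms: none
Why: Heterogeneous hydrogenation should deliver H2 to the convex face that carries the angular methyl, as in hydrogenations of angularly methylated hydrindenones, giving the cis-fused lactone; this fixes the ring C methine and places the lactone α-carbon and the OCH2 carbon cis on ring C.

Step 9
Reactants: 11 3-bromobut-3-en-1-ol
Product: 12 2-bromo-4-iodobut-1-ene
Conditions: I2, PPh3, imidazole, CH2Cl2, 0 °C → rt
Reagents that add atoms: iodine, II
Why: Appel-type iodination of a primary alcohol by SN2 displacement of the oxyphosphonium group, with the vinyl bromide inert.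

Step 10
Reactants: 10 (4aR,5R,7aS)-5-(1,3-dioxolan-2-ylmethyl)-5,7a-dimethylhexahydrocyclopenta[c]pyran-3(1H)-one; 12 2-bromo-4-iodobut-1-ene
Product: 13 (4aR,5R,7aS)-4-(3-bromobut-3-en-1-yl)-5-(1,3-dioxolan-2-ylmethyl)-5,7a-dimethylhexahydrocyclopenta[c]pyran-3(1H)-one (both epimers at the lactone α-carbon)
Conditions: LiN(i-Pr)2, THF, −78 °C; then 12, DMPU, −78 → −20 °C
Reagents that add atoms: none
Why: SN2 alkylation of the lactone lithium enolate with the primary iodide; the new α-centre is an inconsequential epimer mixture because this carbon becomes a planar radical in step 14.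

Step 11
Reactants: 13 (4aR,5R,7aS)-4-(3-bromobut-3-en-1-yl)-5-(1,3-dioxolan-2-ylmethyl)-5,7a-dimethylhexahydrocyclopenta[c]pyran-3(1H)-one
Product: 15 5-bromo-2-[(1R,2S,5R)-5-(1,3-dioxolan-2-ylmethyl)-2-formyl-2,5-dimethylcyclopentyl]hex-5-enoic acid, via tetrabutylammonium hydroxy-carboxylate 14 (not isolated)
Conditions: Bu4NOH, THF/H2O, 40 °C; evaporate; Dess–Martin periodinane, pyridine, CH2Cl2, 0 °C; 1 M HCl work-up (pH 4)
Reagents that add atoms: tetrabutylammonium hydroxide, CCCC[N+](CCCC)(CCCC)CCCC.[OH-]
Why: Saponification opens the lactone to the ammonium carboxylate, which cannot relactonize, and Dess–Martin oxidation converts the freed neopentyl primary alcohol into the non-enolizable aldehyde.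

Step 12
Reactants: 16 3-bromocyclopent-2-en-1-one
Product: 17 3-(4,4,5,5-tetramethyl-1,3,2-dioxaborolan-2-yl)cyclopent-2-en-1-one
Conditions: B2pin2, PdCl2(dppf) (3 mol %), KOAc, dioxane, 80 °C
Reagents that add atoms: bis(pinacolato)diboron, CC1(C)OB(OC1(C)C)B1OC(C)(C)C(C)(C)O1
Why: Miyaura borylation of the β-bromo enone (oxidative addition, acetate-assisted transmetalation, reductive elimination).

Step 13
Reactants: 15 5-bromo-2-[(1R,2S,5R)-5-(1,3-dioxolan-2-ylmethyl)-2-formyl-2,5-dimethylcyclopentyl]hex-5-enoic acid; 17 3-(4,4,5,5-tetramethyl-1,3,2-dioxaborolan-2-yl)cyclopent-2-en-1-one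
Product: 18 2-[(1R,2S,5R)-5-(1,3-dioxolan-2-ylmethyl)-2-formyl-2,5-dimethylcyclopentyl]-5-(3-oxocyclopent-1-en-1-yl)hex-5-enoic acid (both epimers at the acid α-carbon)
Conditions: PdCl2(dppf) (5 mol %), K3PO4, dioxane/H2O, 60 °C; pH 4 work-up
Reagents that add atoms: none
Why: Suzuki–Miyaura sp2–sp2 coupling of the 2-bromoalkene with the β-boryl enone builds the cross-conjugated dienone, and the carboxylate and the non-enolizable aldehyde should tolerate aqueous phosphate.

Step 14
Reactants: 18 2-[(1R,2S,5R)-5-(1,3-dioxolan-2-ylmethyl)-2-formyl-2,5-dimethylcyclopentyl]-5-(3-oxocyclopent-1-en-1-yl)hex-5-enoic acid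
Product: 20 tetracyclic dienone (ring skeleton of the target; C=O at the ring A methyl-bearing position conjugated to the ring A/B C=C; exocyclic CH2= at the ring D methyl-bearing position; (1,3-dioxolan-2-yl)methyl on ring C; five ring stereocentres as in the target), via aldol adduct 19 (not isolated)
Conditions: Ir[dF(CF3)ppy]2(dtbbpy)PF6 (2 mol %), K2HPO4, DMF (0.01 M), 450 nm LEDs, 25 °C; then DBU, 40 °C
Reagents that add atoms: none
Why: The carboxylate is oxidized by the excited trivalent iridium photocatalyst and loses CO2 to give a secondary alkyl radical at the future ring B/D fusion CH; this nucleophilic radical closes ring D by 5-exo-trig Giese addition to the fully substituted β-carbon of the cyclopentenone, creating the quaternary carbon shared by rings A, B and D, and the resulting α-keto radical is reduced by divalent iridium to the enolate (radical-polar crossover). The enolate carbon, the future ring A alkene carbon, then closes ring B by 6-(enolexo)-exo-trig aldol addition to the non-enolizable neopentyl aldehyde on ring C, and DBU completes the E1cB loss of water to the conjugated enone, whose C=C is the trisubstituted alkene of the target. The closest known reaction types are the photoredox decarboxylative radical conjugate addition of aliphatic acids to cyclic enones and reductive radical cyclization–aldol sequences, followed by an ordinary aldol condensation. At the radical carbon the enone should add anti to the side-chain-bearing quaternary carbon of ring C, in the rotamer that keeps the tether between the ring C methine hydrogen and that quaternary carbon (control by the resident ring C stereocentres); at the new quaternary carbon the bulky ring C substituent should sit pseudo-equatorial in the chair-like 5-hexenyl transition state and end cis to the enone α-carbon, the only arrangement from which the cis-fused ring B can close. The step needs 5-exo attack at the carbonyl-activated β-carbon to win over 5-endo attack at the methylene terminus and over 1,5-hydrogen transfer; the polarity-matched enone and the absence of any other alkene (the allyl group is masked as a dioxolane) secure this, and the aldehyde offers the radical no favourable ring closure.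

Step 15
Reactants: 20 tetracyclic dienone
Product: 21 tetracyclic triene (20 with the ring A C=O replaced by C=CH2)
Conditions: Ph3PCH3Br, KOt-Bu, THF, 0 °C → rt
Reagents that add atoms: methyltriphenylphosphonium bromide, C[P+](c1ccccc1)(c1ccccc1)c1ccccc1.[Br-]
Why: Wittig methylenation (1,2-addition of the non-stabilized ylide to the conjugated cyclopentanone) converts C=O into the exocyclic methylene that supplies the last skeletal carbon.

Step 16
Reactants: 21 tetracyclic triene
Product: 22 tetracyclic dioxolane (ring skeleton and all seven ring stereocentres of the target; side chain replaced by CH2–(1,3-dioxolan-2-yl))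
Conditions: 2-nitrobenzenesulfonohydrazide (excess), Et3N, CH2Cl2, rt
Reagents that add atoms: none
Why: Diimide reduction transfers H2 suprafacially to the two 1,1-disubstituted alkenes without migration or 1,4-addition and spares the shielded trisubstituted alkene; at ring A it should approach the face opposite the ring D carbon that projects from the shared quaternary carbon, and at ring D the convex face away from ring B, so both new methyls end on the hindered faces as in the target.

Step 17
Reactants: 22 tetracyclic dioxolane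
Product: 23 tetracyclic aldehyde (22 with CH2CHO in place of the dioxolanylmethyl group)
Conditions: 2 M HCl, THF, rt
Reagents that add atoms: water, O
Why: Acid-catalysed acetal hydrolysis, to which the hindered trisubstituted alkene and the hydrocarbon skeleton should be inert.

Step 18
Reactants: 24 (E)-3-iodo-2-methylprop-2-en-1-ol
Product: 25 tert-butyl{[(E)-3-iodo-2-methylprop-2-en-1-yl]oxy}dimethylsilane
Conditions: TBSCl, imidazole, DMF, rt
Reagents that add atoms: tert-butyldimethylsilyl chloride, CC(C)(C)[Si](C)(C)Cl
Why: Imidazole-promoted silylation of the primary allylic alcohol, which leaves the alkene geometry untouched.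

Step 19
Reactants: 23 tetracyclic aldehyde; 25 tert-butyl{[(E)-3-iodo-2-methylprop-2-en-1-yl]oxy}dimethylsilane
Product: 26 (S)-allylic alcohol (ring C side chain CH2–CH(OH)–CH=C(CH3)–CH2OSi(t-Bu)Me2; E alkene; ring stereocentres as in 22)
Conditions: CrCl2, NiCl2 (2 mol %), N-[2-(4-isopropyl-4,5-dihydrooxazol-2-yl)-6-methylphenyl]methanesulfonamide (enantiomer chosen for the S carbinol), Et3N, THF, rt
Reagents that add atoms: none
Why: Nozaki–Hiyama–Kishi coupling in which the alkenylchromium formed through nickel catalysis adds only to the aldehyde with retention of the E geometry, and the chiral oxazoline–sulfonamide ligand on chromium should set the new carbinol as S by reagent control.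

Step 20
Reactants: 26 (S)-allylic alcohol
Product: 27 (S,S,S)-triol silyl ether (side chain CH2–CH(OH)–CH(OH)–C(OH)(CH3)–CH2OSi(t-Bu)Me2)
Conditions: OsO4 (5 mol %), N-methylmorpholine N-oxide, acetone/H2O, 0 °C
Reagents that add atoms: osmium tetroxide, O=[Os](=O)(=O)=O; N-methylmorpholine N-oxide, C[N+]1([O-])CCOCC1; water, O
Why: Catalytic OsO4 syn-dihydroxylation of the E allylic alcohol, in which osmium should attack anti to the resident hydroxyl in the conformer whose carbinol hydrogen eclipses the alkene (allylic 1,3-strain with the cis methyl); this sets the anti relationship to the existing carbinol and, through syn addition to the E alkene, both new carbinol centres, while the ring alkene is too shielded to react.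

Step 21
Reactants: 27 (S,S,S)-triol silyl ether
Product: 28 (S,S,S)-tetraol (side chain CH2–CH(OH)–CH(OH)–C(OH)(CH3)–CH2OH)
Conditions: HF·pyridine, THF/pyridine, 0 °C
Reagents that add atoms: none
Why: Fluoride-mediated cleavage of the primary silyl ether, which affects no stereocentre.

Step 22
Reactants: 28 (S,S,S)-tetraol
Product: 30 CNP0393869.2 (target), via primary tosylate 29 (not isolated)
Conditions: TsCl, Bu2SnO (5 mol %), Et3N, CH2Cl2, 0 °C; then K2CO3, MeOH, 0 °C
Reagents that add atoms: none
Why: Tin-catalysed regioselective sulfonylation of the primary hydroxyl followed by 3-exo-tet Williamson closure by the adjacent tertiary alkoxide should form the epoxide with retention at the tertiary carbon, since no bond to that carbon is broken.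

Compound list
1 | 2,5-dimethylcyclopentan-1-one (cis/trans mixture) | CC1CCC(C)C1=O | starting material
2 | [(2,5-dimethylcyclopent-1-en-1-yl)oxy]trimethylsilane (racemic) | CC1CCC(C)=C1O[Si](C)(C)C | intermediate
3 | (2R)-2,5-dimethyl-2-(prop-2-en-1-yl)cyclopentan-1-one (both methine epimers) | CC1CC[C@](C)(CC=C)C1=O | intermediate
4 | {[(5R)-2,5-dimethyl-5-(prop-2-en-1-yl)cyclopent-1-en-1-yl]oxy}trimethylsilane | CC1=C(O[Si](C)(C)C)[C@@](C)(CC=C)CC1 | intermediate
5 | (2R,5R)-5-(hydroxymethyl)-2,5-dimethyl-2-(prop-2-en-1-yl)cyclopentan-1-one | OC[C@@]1(C)CC[C@](C)(CC=C)C1=O | intermediate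
6 | [(1R,3R)-1,3-dimethyl-2-oxo-3-(prop-2-en-1-yl)cyclopentyl]methyl 2-(diethoxyphosphoryl)acetate | CCOP(=O)(OCC)CC(=O)OC[C@@]1(C)CC[C@](C)(CC=C)C1=O | intermediate
7 | (5R,7aS)-5,7a-dimethyl-5-(prop-2-en-1-yl)-5,6,7,7a-tetrahydrocyclopenta[c]pyran-3(1H)-one | O=C1OC[C@@]2(C)CC[C@](C)(CC=C)C2=C1 | intermediate
8 | 2-[(5R,7aS)-5,7a-dimethyl-3-oxo-1,3,5,6,7,7a-hexahydrocyclopenta[c]pyran-5-yl]acetaldehyde | O=C1OC[C@@]2(C)CC[C@](C)(CC=O)C2=C1 | intermediate
9 | (5R,7aS)-5-(1,3-dioxolan-2-ylmethyl)-5,7a-dimethyl-5,6,7,7a-tetrahydrocyclopenta[c]pyran-3(1H)-one | O=C1OC[C@@]2(C)CC[C@](C)(CC3OCCO3)C2=C1 | intermediate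
10 | (4aR,5R,7aS)-5-(1,3-dioxolan-2-ylmethyl)-5,7a-dimethylhexahydrocyclopenta[c]pyran-3(1H)-one | O=C1OC[C@@]2(C)CC[C@](C)(CC3OCCO3)[C@H]2C1 | intermediate
11 | 3-bromobut-3-en-1-ol | OCCC(Br)=C | starting material
12 | 2-bromo-4-iodobut-1-ene | C=C(Br)CCI | intermediate
13 | (4aR,5R,7aS)-4-(3-bromobut-3-en-1-yl)-5-(1,3-dioxolan-2-ylmethyl)-5,7a-dimethylhexahydrocyclopenta[c]pyran-3(1H)-one (α-epimers) | O=C1OC[C@@]2(C)CC[C@](C)(CC3OCCO3)[C@H]2C1CCC(Br)=C | intermediate
14 | tetrabutylammonium 5-bromo-2-[(1R,2S,5R)-5-(1,3-dioxolan-2-ylmethyl)-2-(hydroxymethyl)-2,5-dimethylcyclopentyl]hex-5-enoate | OC[C@@]1(C)CC[C@](C)(CC3OCCO3)[C@H]1C(CCC(Br)=C)C(=O)[O-].CCCC[N+](CCCC)(CCCC)CCCC | intermediate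
15 | 5-bromo-2-[(1R,2S,5R)-5-(1,3-dioxolan-2-ylmethyl)-2-formyl-2,5-dimethylcyclopentyl]hex-5-enoic acid | O=C[C@@]1(C)CC[C@](C)(CC3OCCO3)[C@H]1C(CCC(Br)=C)C(=O)O | intermediate
16 | 3-bromocyclopent-2-en-1-one | O=C1CCC(Br)=C1 | starting material
17 | 3-(4,4,5,5-tetramethyl-1,3,2-dioxaborolan-2-yl)cyclopent-2-en-1-one | O=C1CCC(B2OC(C)(C)C(C)(C)O2)=C1 | intermediate
18 | 2-[(1R,2S,5R)-5-(1,3-dioxolan-2-ylmethyl)-2-formyl-2,5-dimethylcyclopentyl]-5-(3-oxocyclopent-1-en-1-yl)hex-5-enoic acid | O=C[C@@]1(C)CC[C@](C)(CC3OCCO3)[C@H]1C(CCC(=C)C2=CC(=O)CC2)C(=O)O | intermediate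
19 | tetracyclic aldol adduct (β-hydroxy ketone; rings A–D closed; CH–CH(OH) where 20 has the ring A/B C=C) | O=C1CC[C@@]23C1C(O)[C@@]1(C)CC[C@](C)(CC4OCCO4)[C@H]1[C@@H]2CCC3=C | intermediate
20 | tetracyclic dienone (ring A ketone conjugated to the ring A/B C=C; ring D exocyclic methylene; dioxolanylmethyl on ring C) | O=C1CC[C@@]23C1=C[C@@]1(C)CC[C@](C)(CC4OCCO4)[C@H]1[C@@H]2CCC3=C | intermediate
21 | tetracyclic triene (ring A and ring D exocyclic methylenes) | C=C1CC[C@@]23C1=C[C@@]1(C)CC[C@](C)(CC4OCCO4)[C@H]1[C@@H]2CCC3=C | intermediate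
22 | tetracyclic dioxolane (all seven ring stereocentres of the target) | C[C@H]1CC[C@@]23C1=C[C@@]1(C)CC[C@](C)(CC4OCCO4)[C@H]1[C@@H]2CC[C@@H]3C | intermediate
23 | tetracyclic aldehyde (CH2CHO on ring C) | C[C@H]1CC[C@@]23C1=C[C@@]1(C)CC[C@](C)(CC=O)[C@H]1[C@@H]2CC[C@@H]3C | intermediate
24 | (E)-3-iodo-2-methylprop-2-en-1-ol | OC/C(C)=C/I | starting material
25 | tert-butyl{[(E)-3-iodo-2-methylprop-2-en-1-yl]oxy}dimethylsilane | CC(C)(C)[Si](C)(C)OC/C(C)=C/I | intermediate
26 | (S)-allylic alcohol with E-alkene and primary silyl ether | C[C@H]1CC[C@@]23C1=C[C@@]1(C)CC[C@](C)(C[C@H](O)/C=C(\C)CO[Si](C)(C)C(C)(C)C)[C@H]1[C@@H]2CC[C@@H]3C | intermediate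
27 | (S,S,S)-triol silyl ether | C[C@H]1CC[C@@]23C1=C[C@@]1(C)CC[C@](C)(C[C@H](O)[C@H](O)[C@](O)(C)CO[Si](C)(C)C(C)(C)C)[C@H]1[C@@H]2CC[C@@H]3C | intermediate
28 | (S,S,S)-tetraol | C[C@H]1CC[C@@]23C1=C[C@@]1(C)CC[C@](C)(C[C@H](O)[C@H](O)[C@](O)(C)CO)[C@H]1[C@@H]2CC[C@@H]3C | intermediate
29 | primary tosylate of 28 | C[C@H]1CC[C@@]23C1=C[C@@]1(C)CC[C@](C)(C[C@H](O)[C@H](O)[C@](O)(C)COS(=O)(=O)c5ccc(C)cc5)[C@H]1[C@@H]2CC[C@@H]3C | intermediate
30 | CNP0393869.2 | C[C@H]1CC[C@@]23C1=C[C@@]1(C)CC[C@](C)(C[C@H](O)[C@H](O)[C@]4(C)CO4)[C@H]1[C@@H]2CC[C@@H]3C | target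

Total step count: 22. Longest linear sequence: 19 steps (1–8, 10, 11, 13–17, 19–22).

Steps most likely to fail

Step 14. The radical may be quenched before it cyclizes, may close 5-endo on the methylene terminus, or may add with poor facial selectivity at the radical carbon; the aldol closure may also lag behind protonation. The fallback separates the two bond formations into known single reactions and keeps the aldehyde out of the radical step. It sets out from 14: Suzuki coupling of the carboxylate with 17 (PdCl2(dppf), K3PO4) should give the hydroxy acid dienone F1. Irradiation with the same iridium photocatalyst and K2HPO4 in DMF should then give, by decarboxylative 5-exo Giese cyclization alone, the spiro keto alcohol F2, at which stage diastereomers can be separated. Dess–Martin oxidation should give the spiro keto aldehyde F3, and KOH in MeOH should close ring B by aldol condensation, returning to 20.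

Step 4. Facial selectivity in the addition of formaldehyde to the tetrasubstituted enol ether may be poor, because the two faces differ only by methyl versus allyl on the neighbouring quaternary carbon. The fallback reverses the order of the two quaternary-centre-forming events, so that the diastereoselective event is the palladium allylation next to a bulky silyloxymethyl group. It sets out from 2: the Sc-catalysed hydroxymethylation of step 4, now an enantioselective step on the simple enol ether, should give (2R)-2-(hydroxymethyl)-2,5-dimethylcyclopentan-1-one F4. TBSCl and imidazole should give the silyl ether F5, and LiN(i-Pr)2 with TMSCl the silyl enol ether F6. Allylation under the conditions of step 2 should give the trans-dimethyl ketone F7, since the allyl group should enter anti to the silyloxymethyl group in the sense also favoured by the ligand. HF·pyridine then returns to 5.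

Step 8. Hydrogen may be delivered to the wrong face of the hindered conjugated alkene, giving the trans-fused lactone, or the reduction may stall. The fallback uses hydroxyl-directed homogeneous hydrogenation. It sets out from 8: NaBH4 in MeOH at −40 °C should give the hydroxyethyl unsaturated lactone F8. Hydrogenation with [Ir(cod)(PCy3)(py)]PF6 in CH2Cl2 should deliver hydrogen from the face of the hydroxyethyl arm, which is the face of the angular methyl, and give the cis-fused hydroxyethyl lactone F9. Dess–Martin oxidation should give the aldehyde F10, and ethylene glycol with p-TsOH returns to 10.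

Further compounds
F1 | step 14 | 2-[(1R,2S,5R)-5-(1,3-dioxolan-2-ylmethyl)-2-(hydroxymethyl)-2,5-dimethylcyclopentyl]-5-(3-oxocyclopent-1-en-1-yl)hex-5-enoic acid | OC[C@@]1(C)CC[C@](C)(CC3OCCO3)[C@H]1C(CCC(=C)C2=CC(=O)CC2)C(=O)O
F2 | step 14 | spiro keto alcohol (ring D closed; cyclopentan-3-one ring A spiro-linked at the new quaternary carbon; CH2OH on ring C) | OC[C@@]1(C)CC[C@](C)(CC3OCCO3)[C@H]1[C@@H]4CCC(=C)[C@@]45CCC(=O)C5
F3 | step 14 | spiro keto aldehyde (F2 with CHO on ring C) | O=C[C@@]1(C)CC[C@](C)(CC3OCCO3)[C@H]1[C@@H]4CCC(=C)[C@@]45CCC(=O)C5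
F4 | step 4 | (2R)-2-(hydroxymethyl)-2,5-dimethylcyclopentan-1-one | OC[C@@]1(C)CCC(C)C1=O
F5 | step 4 | (2R)-2-{[(tert-butyldimethylsilyl)oxy]methyl}-2,5-dimethylcyclopentan-1-one | CC(C)(C)[Si](C)(C)OC[C@@]1(C)CCC(C)C1=O
F6 | step 4 | tert-butyldimethyl{[(1R)-1,3-dimethyl-2-(trimethylsilyloxy)cyclopent-2-en-1-yl]methoxy}silane | CC(C)(C)[Si](C)(C)OC[C@@]1(C)CCC(C)=C1O[Si](C)(C)C
F7 | step 4 | (2R,5R)-5-{[(tert-butyldimethylsilyl)oxy]methyl}-2,5-dimethyl-2-(prop-2-en-1-yl)cyclopentan-1-one | CC(C)(C)[Si](C)(C)OC[C@@]1(C)CC[C@](C)(CC=C)C1=O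
F8 | step 8 | (5R,7aS)-5-(2-hydroxyethyl)-5,7a-dimethyl-5,6,7,7a-tetrahydrocyclopenta[c]pyran-3(1H)-one | O=C1OC[C@@]2(C)CC[C@](C)(CCO)C2=C1
F9 | step 8 | (4aR,5R,7aS)-5-(2-hydroxyethyl)-5,7a-dimethylhexahydrocyclopenta[c]pyran-3(1H)-one | O=C1OC[C@@]2(C)CC[C@](C)(CCO)[C@H]2C1
F10 | step 8 | 2-[(4aR,5R,7aS)-5,7a-dimethyl-3-oxooctahydrocyclopenta[c]pyran-5-yl]acetaldehyde | O=C1OC[C@@]2(C)CC[C@](C)(CC=O)[C@H]2C1
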